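The route rests on disconnecting C3–C4 of the seven-membered ring (atom numbers are given below the key-step line). In that ring the C1(Me)=C2 alkene lies one methylene (C3) from quaternary C4, while C8–C9 flanks the five-membered ring: the footprint of a cis-divinylcyclopropane Cope rearrangement. Heating a 2-(cis-2-methyl-2-vinylcyclopropyl)-3-methyl-4-silyloxycyclopent-2-enone breaks the cyclopropane bond C1–C9, forms C3–C4, closes the seven-membered ring and fixes the C4 methyl stereocentre in one operation. The precursor is made as a single cis diastereomer, its cyclopropane configuration matched to the C5 silyl ether, by Negishi coupling of an enantiopure iodoenone with a stereodefined cyclopropylzinc.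

Key step: step 9

Numbering used throughout (not IUPAC): seven-membered ring C1(Me)=C2–C3–C4(Me)–C8–C9(O-ester)–C10; five-membered ring C4–C5(OH)–C6–C7(OH)(iPr)–C8. "Upper face" means the face of the C4 methyl. In the target, C4–Me, C5–OH and C7–OH are on the upper face; H8, the C7 isopropyl group and the C9 ester oxygen are on the lower face.

Remark on the precursor configuration: in the boat transition state the breaking C1–C9 bond and the forming C3–C4 bond lie on the same face of the C9–C8=C4 unit. With the (4R) silyl ether, only the cis isomer with a (1R,2R)-cyclopropane has that face anti to the silyloxy group. The cis isomer with a (1S,2S)-cyclopropane would bond C3 syn to the silyl ether and give the C4 epimer. Trans isomers would first have to epimerise by C1–C9 homolysis, and in them the C1 methyl is cis to the enone arm and open to a homodienyl 1,5-hydrogen shift. Precursor 13 is therefore specified and made as the (1R,2R),(4R) isomer.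

Assumptions: (a) (R)-4-(tert-butyldimethylsilyloxy)cyclopent-2-en-1-one is bought as such. (b) The (4R,5R)-dioxaborolane of step 5 is the enantiomer that converts (E)-cinnamyl alcohol into (1S,2S)-(2-phenylcyclopropyl)methanol; the same facial rule gives 8.

Step 1
Reactants: 1 (R)-4-(tert-butyldimethylsilyloxy)cyclopent-2-en-1-one
Product: 2 (3R,4R)-4-(tert-butyldimethylsilyloxy)-3-methyl-1-(trimethylsilyloxy)cyclopent-1-ene (methyl trans to the silyloxy group)
Conditions: Me2CuLi (from MeLi, CuI), TMSCl, THF, −78 °C
Reagents that add atoms: lithium dimethylcuprate, [Li+].C[Cu-]C; chlorotrimethylsilane, C[Si](C)(C)Cl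
Why: Gilman cuprate conjugate addition with in situ silyl trapping: methyl adds to C3 anti to the neighbouring silyloxy group and O-silylation of the enolate forestalls β-elimination of that group (the new C3 centre is removed again in step 2).

Step 2
Reactants: 2 (3R,4R)-4-(tert-butyldimethylsilyloxy)-3-methyl-1-(trimethylsilyloxy)cyclopent-1-ene
Product: 3 (R)-4-(tert-butyldimethylsilyloxy)-3-methylcyclopent-2-en-1-one
Conditions: Pd(OAc)2 (1.05 equiv), MeCN, rt
Reagents that add atoms: none
Why: Saegusa–Ito oxidation: the palladium enolate formed at C2 can lose hydride only from C3, so the 3-methyl enone is formed regiospecifically and the C4 stereocentre is untouched.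

Step 3
Reactants: 3 (R)-4-(tert-butyldimethylsilyloxy)-3-methylcyclopent-2-en-1-one
Product: 4 (R)-4-(tert-butyldimethylsilyloxy)-2-iodo-3-methylcyclopent-2-en-1-one
Conditions: I2, pyridine, DMAP (cat.), CH2Cl2, 0 °C → rt, dark
Reagents that add atoms: iodine, II
Why: Amine-promoted α-iodination of an enone (conjugate addition of the base, iodination of the enolate, elimination), a standard route to α-iodoenones that tolerates the γ-silyloxy group; no stereocentre is involved.

Step 4
Reactants: 5 prop-2-yn-1-ol (propargyl alcohol)
Product: 7 (Z)-3-iodo-2-methylprop-2-en-1-ol, via alkenylmagnesium alkoxide 6 (not isolated)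
Conditions: MeMgBr (2.5 equiv), CuI (10 mol %), THF/Et2O, −10 °C → rt; then I2, −60 → 0 °C
Reagents that add atoms: methylmagnesium bromide, C[Mg]Br; iodine, II
Why: Copper-catalysed anti-carbomagnesiation of the propargylic alkoxide places methyl on C2 and magnesium on C3 cis to the oxygen in a five-membered chelate, and iodinolysis with retention gives the Z iodide that later becomes the cis cyclopropane.

Step 5
Reactants: 7 (Z)-3-iodo-2-methylprop-2-en-1-ol
Product: 8 [(1R,2R)-2-iodo-1-methylcyclopropyl]methanol (iodine cis to CH2OH)
Conditions: Et2Zn, CH2I2, DME, (4R,5R)-2-butyl-N,N,N′,N′-tetramethyl-1,3,2-dioxaborolane-4,5-dicarboxamide (1.2 equiv), CH2Cl2, −10 °C → rt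
Reagents that add atoms: diiodomethane, ICI
Why: Charette asymmetric Simmons–Smith cyclopropanation: the zinc alkoxide bound to the chiral dioxaborolane directs stereospecific syn transfer of CH2 to one alkene face, so the Z geometry becomes the cis relation of iodine to CH2OH and the ligand sets both new stereocentres (1R,2R).

Step 6
Reactants: 8 [(1R,2R)-2-iodo-1-methylcyclopropyl]methanol
Product: 9 (1R,2R)-2-iodo-1-methylcyclopropane-1-carbaldehyde
Conditions: Dess–Martin periodinane, NaHCO3, CH2Cl2, 0 °C
Reagents that add atoms: none
Why: Dess–Martin oxidation of a primary alcohol under buffered conditions; the aldehyde carbon sits on a quaternary centre, so nothing can epimerise.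

Step 7
Reactants: 9 (1R,2R)-2-iodo-1-methylcyclopropane-1-carbaldehyde
Product: 10 (1R,2R)-1-ethenyl-2-iodo-1-methylcyclopropane (iodine cis to vinyl)
Conditions: Ph3PCH3Br, KN(SiMe3)2, THF, 0 °C; then 9, −78 → 0 °C
Reagents that add atoms: methyltriphenylphosphonium bromide, C[P+](c1ccccc1)(c1ccccc1)c1ccccc1.[Br-]
Why: Wittig methylenation of a non-enolisable aldehyde converts CHO into the vinyl group without touching the cyclopropane stereocentres or the C–I bond.

Step 8
Reactants: 10 (1R,2R)-1-ethenyl-2-iodo-1-methylcyclopropane; 4 (R)-4-(tert-butyldimethylsilyloxy)-2-iodo-3-methylcyclopent-2-en-1-one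
Product: 13 (4R)-4-(tert-butyldimethylsilyloxy)-2-[(1R,2R)-2-ethenyl-2-methylcyclopropyl]-3-methylcyclopent-2-en-1-one (vinyl cis to the enone), via cyclopropyllithium 11 (not isolated), via cyclopropylzinc chloride 12 (not isolated)
Conditions: 10, tBuLi (2.0 equiv), Et2O, −78 °C; ZnCl2 (THF), −78 → 0 °C; then 4, Pd(OAc)2 (5 mol %), SPhos (10 mol %), THF, rt
Reagents that add atoms: none
Why: Negishi coupling: iodine–lithium exchange, transmetalation to zinc and the palladium-catalysed coupling with the α-iodoenone (oxidative addition to zerovalent palladium, reductive elimination) all proceed with retention at the configurationally stable cyclopropyl carbon, so the vinyl group ends cis to the enone and no new stereocentre is formed.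

Step 9
Reactants: 13 (4R)-4-(tert-butyldimethylsilyloxy)-2-[(1R,2R)-2-ethenyl-2-methylcyclopropyl]-3-methylcyclopent-2-en-1-one
Product: 14 (3R,3aR)-3-(tert-butyldimethylsilyloxy)-3a,6-dimethyl-3,3a,4,7-tetrahydroazulen-1(2H)-one (C7 ketone conjugated to C8=C9, C1(Me)=C2, quaternary C4 with its methyl cis to C5–OTBS)
Conditions: toluene (0.02 M), BHT (cat.), 100 °C, sealed tube
Reagents that add atoms: none
Why: Concerted [3,3]-sigmatropic shift of a cis-1,2-divinylcyclopropane (divinylcyclopropane–cycloheptadiene Cope rearrangement), a known reaction type also for substrates in which one vinyl arm is an enone, here the cyclopentenone C8=C4 bond. The seven-membered ring closes by ring expansion of the cyclopropane through a boat transition state with both arms folded over the three-membered ring: C1–C9 breaks as C3–C4 forms, and the new C8=C9 bond stays conjugated to the C7 ketone. The one new stereocentre, quaternary C4, is controlled by the cyclopropane configuration, because breaking and forming bonds lie on the same face of the C9–C8=C4 unit and in the (1R,2R) isomer that face is anti to the C5 silyloxy group, so the methyl ends cis to the C5 oxygen. The step needs this facial selectivity and a workable rate although the C4 methyl points over the cyclopropane CH2 in the boat; the stereodefined cis precursor secures the first without any thermal cis/trans stereomutation, and strain release with retained enone conjugation should secure the second at about 100 °C.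

Step 10
Reactants: 14 bicyclic dienone (3R,3aR)-3-(tert-butyldimethylsilyloxy)-3a,6-dimethyl-3,3a,4,7-tetrahydroazulen-1(2H)-one
Product: 15 tertiary allylic alcohol (isopropyl added at C7; C7–OH on the upper face, cis to C5–OTBS and C4–Me; isopropyl on the lower face; C8=C9 and C1=C2 retained)
Conditions: iPrMgCl, CeCl3 (anhydrous), THF, −78 °C
Reagents that add atoms: isopropylmagnesium chloride, CC(C)[Mg]Cl
Why: Organocerium 1,2-addition (low basicity suppresses enolisation, β-elimination of the C5 silyloxy group and conjugate addition): isopropyl attacks C7 from the lower face, away from the C5 silyloxy group and the C4 methyl, so the C7 hydroxyl ends on the upper face.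

Step 11
Reactants: 15 tertiary allylic alcohol
Product: 16 epoxy alcohol (C8–C9 epoxide with its oxygen on the upper face, cis to C7–OH; C1=C2 retained)
Conditions: VO(acac)2 (5 mol %), tBuOOH, CH2Cl2, 0 °C → rt
Reagents that add atoms: tert-butyl hydroperoxide, CC(C)(C)OO
Why: Vanadium-catalysed hydroxyl-directed epoxidation: the C7 vanadate ester delivers oxygen to the allylic C8=C9 bond on the face of the hydroxyl and leaves the non-allylic C1=C2 bond alone.

Step 12
Reactants: 16 epoxy alcohol
Product: 17 syn-1,3-diol (C7–OH and C9–OH on the upper face, H8 on the lower face, trans ring fusion)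
Conditions: Cp2TiCl2 (2.5 equiv), Mn dust, THF, rt (gives Cp2TiCl, trivalent titanium); then 16, H2O (10 equiv), rt
Reagents that add atoms: none
Why: Nugent–RajanBabu reductive epoxide opening: trivalent titanium cleaves the C8–O bond homolytically to the tertiary C8 radical (no cation, hence no semipinacol shift from C7), and hydrogen-atom transfer from the titanocene aqua complex should arrive on the lower face, opposite the titanium-bound C9 and C7 oxygens and the C4 methyl, giving H8 trans to that methyl and the C7/C9 syn-diol.

Step 13
Reactants: 17 syn-1,3-diol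
Product: 18 β-hydroxy ketone (C9 ketone; C7–OH upper face, H8 lower face)
Conditions: Dess–Martin periodinane, NaHCO3, CH2Cl2, 0 °C → rt
Reagents that add atoms: none
Why: Dess–Martin oxidation selects the only oxidisable (secondary) hydroxyl under buffered neutral conditions that spare the tertiary aldol unit; the trans ring fusion, which keeps C9 trans to the C7 isopropyl group, is also the epimer expected to be favoured should C8 enolise.

Step 14
Reactants: 18 β-hydroxy ketone
Product: 19 anti-1,3-diol (C9–OH on the lower face, trans to C7–OH and cis to H8)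
Conditions: Me4NBH(OAc)3, MeCN/AcOH (1:1), −30 → 0 °C
Reagents that add atoms: none
Why: Evans–Saksena reduction: the triacetoxyborohydride exchanges onto the C7 hydroxyl and delivers hydride intramolecularly to the upper face of the C9 carbonyl, so the new C9 hydroxyl ends on the lower face, anti to C7–OH as in the target.

Step 15
Reactants: 20 4-hydroxybenzoic acid
Product: 22 4-(tert-butyldimethylsilyloxy)benzoic acid, via bis-silyl derivative 21 (not isolated)
Conditions: TBSCl (2.3 equiv), imidazole, DMF, rt; then AcOH (cat.), MeOH/H2O, rt
Reagents that add atoms: tert-butyldimethylsilyl chloride, CC(C)(C)[Si](C)(C)Cl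
Why: Exhaustive silylation followed by solvolysis of the much more labile silyl ester leaves only the phenol protected (standard protecting-group chemistry).

Step 16
Reactants: 19 anti-1,3-diol; 22 4-(tert-butyldimethylsilyloxy)benzoic acid
Product: 24 bis-silyl ether of the target (C9 4-(tert-butyldimethylsilyloxy)benzoate, C5–OTBS, free C7–OH), via mixed anhydride 23 (not isolated)
Conditions: 22, 2,4,6-trichlorobenzoyl chloride, Et3N, toluene, rt; then 19, DMAP, toluene, rt → 50 °C
Reagents that add atoms: none
Why: Yamaguchi esterification: the mixed anhydride and DMAP generate an acylpyridinium ion that acylates the hindered secondary C9 hydroxyl with retention at C9, while the tertiary C7 hydroxyl does not react.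

Step 17
Reactants: 24 bis-silyl ether of the target
Product: 25 target CNP0215209.2 (C9 4-hydroxybenzoate; C5–OH, C7–OH and C4–Me on the upper face; H8, isopropyl and ester oxygen on the lower face)
Conditions: HF·pyridine, pyridine/THF, 0 °C → rt
Reagents that add atoms: none
Why: Fluoride-mediated desilylation removes the aryl and the secondary alkyl silyl ether together; the buffered, non-basic medium leaves the ester, the tertiary alcohol and the alkene untouched and no stereocentre is affected.

Compound list
1 | (R)-4-(tert-butyldimethylsilyloxy)cyclopent-2-en-1-one | O=C1C=C[C@H](O[Si](C)(C)C(C)(C)C)C1 | starting material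
2 | (3R,4R)-4-(tert-butyldimethylsilyloxy)-3-methyl-1-(trimethylsilyloxy)cyclopent-1-ene | C[Si](C)(C)OC1=C[C@@H](C)[C@H](O[Si](C)(C)C(C)(C)C)C1 | intermediate
3 | (R)-4-(tert-butyldimethylsilyloxy)-3-methylcyclopent-2-en-1-one | O=C1C=C(C)[C@H](O[Si](C)(C)C(C)(C)C)C1 | intermediate
4 | (R)-4-(tert-butyldimethylsilyloxy)-2-iodo-3-methylcyclopent-2-en-1-one | O=C1C(I)=C(C)[C@H](O[Si](C)(C)C(C)(C)C)C1 | intermediate
5 | prop-2-yn-1-ol | C#CCO | starting material
6 | bromomagnesium (Z)-3-(bromomagnesio)-2-methylprop-2-en-1-olate (not isolated) | Br[Mg]/C=C(C)\CO[Mg]Br | intermediate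
7 | (Z)-3-iodo-2-methylprop-2-en-1-ol | OC/C(C)=C\I | intermediate
8 | [(1R,2R)-2-iodo-1-methylcyclopropyl]methanol | OC[C@@]1(C)C[C@H]1I | intermediate
9 | (1R,2R)-2-iodo-1-methylcyclopropane-1-carbaldehyde | O=C[C@@]1(C)C[C@H]1I | intermediate
10 | (1R,2R)-1-ethenyl-2-iodo-1-methylcyclopropane | C=C[C@@]1(C)C[C@H]1I | intermediate
11 | cis-(2-ethenyl-2-methylcyclopropyl)lithium, configuration of 10 retained (not isolated) | C=C[C@@]1(C)C[C@H]1[Li] | intermediate
12 | cis-(2-ethenyl-2-methylcyclopropyl)zinc chloride, configuration of 10 retained (not isolated) | C=C[C@@]1(C)C[C@H]1[Zn]Cl | intermediate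
13 | (4R)-4-(tert-butyldimethylsilyloxy)-2-[(1R,2R)-2-ethenyl-2-methylcyclopropyl]-3-methylcyclopent-2-en-1-one | C=C[C@@]1(C)C[C@H]1C2=C(C)[C@H](O[Si](C)(C)C(C)(C)C)CC2=O | intermediate
14 | (3R,3aR)-3-(tert-butyldimethylsilyloxy)-3a,6-dimethyl-3,3a,4,7-tetrahydroazulen-1(2H)-one | CC1=CC[C@@]2(C)[C@H](O[Si](C)(C)C(C)(C)C)CC(=O)C2=CC1 | intermediate
15 | tertiary allylic alcohol (C7–OH upper face, isopropyl lower face, C8=C9, C1=C2, C5–OTBS) | CC1=CC[C@@]2(C)[C@H](O[Si](C)(C)C(C)(C)C)C[C@@](O)(C(C)C)C2=CC1 | intermediate
16 | epoxy alcohol (C8–C9 epoxide oxygen on the upper face, cis to C7–OH) | CC1=CC[C@@]2(C)[C@H](O[Si](C)(C)C(C)(C)C)C[C@@](O)(C(C)C)[C@]23O[C@@H]3C1 | intermediate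
17 | syn-1,3-diol (C7–OH and C9–OH upper face, H8 lower face) | CC1=CC[C@@]2(C)[C@H](O[Si](C)(C)C(C)(C)C)C[C@@](O)(C(C)C)[C@@H]2[C@H](O)C1 | intermediate
18 | β-hydroxy ketone (C9 ketone, C7–OH upper face, H8 lower face) | CC1=CC[C@@]2(C)[C@H](O[Si](C)(C)C(C)(C)C)C[C@@](O)(C(C)C)[C@@H]2C(=O)C1 | intermediate
19 | anti-1,3-diol (C9–OH lower face, C7–OH upper face, H8 lower face) | CC1=CC[C@@]2(C)[C@H](O[Si](C)(C)C(C)(C)C)C[C@@](O)(C(C)C)[C@@H]2[C@@H](O)C1 | intermediate
20 | 4-hydroxybenzoic acid | O=C(O)c1ccc(O)cc1 | starting material
21 | tert-butyldimethylsilyl 4-(tert-butyldimethylsilyloxy)benzoate (not isolated) | CC(C)(C)[Si](C)(C)OC(=O)c1ccc(O[Si](C)(C)C(C)(C)C)cc1 | intermediate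
22 | 4-(tert-butyldimethylsilyloxy)benzoic acid | O=C(O)c1ccc(O[Si](C)(C)C(C)(C)C)cc1 | intermediate
23 | 4-(tert-butyldimethylsilyloxy)benzoic 2,4,6-trichlorobenzoic anhydride (not isolated) | O=C(OC(=O)c1c(Cl)cc(Cl)cc1Cl)c1ccc(O[Si](C)(C)C(C)(C)C)cc1 | intermediate
24 | bis-silyl ether of the target (C9 4-(tert-butyldimethylsilyloxy)benzoate, C5–OTBS) | CC1=CC[C@@]2(C)[C@H](O[Si](C)(C)C(C)(C)C)C[C@@](O)(C(C)C)[C@@H]2[C@@H](OC(=O)c2ccc(O[Si](C)(C)C(C)(C)C)cc2)C1 | intermediate
25 | target CNP0215209.2 | CC1=CC[C@@]2(C)[C@H](O)C[C@@](O)(C(C)C)[C@@H]2[C@@H](OC(=O)c2ccc(O)cc2)C1 | target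

Total step count: 17. Longest linear sequence: 13 steps (5 → 25 through steps 4–14, 16 and 17).

Steps most likely to fail

Step 9 (Cope rearrangement). The boat transition state forces the C4 methyl over the cyclopropane methylene, so the rearrangement may be slow. At the higher temperature then needed, reversible C1–C9 homolysis would scramble the cyclopropane configuration, eroding facial control at C4 and opening hydrogen-shift side reactions. The fallback builds the C3–C4 bond intermolecularly and closes the seven-membered ring by metathesis. It sets out from enone 3. Copper-mediated conjugate allylation with silyl trapping (allylMgBr, CuBr·SMe2, TMSCl, THF, −78 °C) should add allyl anti to the silyloxy group and give the 3-allyl silyl enol ether F1. A Mukaiyama aldol reaction (BF3·OEt2, CH2Cl2, −78 °C) with freshly prepared 3-methylbut-3-enal F2 (Dess–Martin oxidation of 3-methylbut-3-en-1-ol, used at once) gives the aldol adduct F3. Ring-closing metathesis of its allyl and 2-methylallyl groups (second-generation Grubbs catalyst, CH2Cl2, 40 °C) forms C1=C2 and the bicyclic β-hydroxy ketone F4. Mesylation and elimination (MsCl, Et3N; then DBU) installs C8=C9 and returns to dienone 14.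

Step 12 (reductive epoxide opening). Hydrogen-atom transfer to the planar C8 radical could take place on the upper face, giving poor facial selectivity and a cis ring fusion. The fallback sets C8 by thermodynamic enolisation instead of kinetic hydrogen-atom transfer. It sets out from epoxy alcohol 16 with the same opening. If the cis-fused diol F5 predominates, Dess–Martin oxidation gives the cis-fused β-hydroxy ketone F6, whose C8 hydrogen is α to the C9 carbonyl. Equilibration with DBU (toluene, rt) should favour the trans-fused epimer, in which C9 is trans to the C7 isopropyl group and the C7 hydroxyl can hydrogen-bond to the ketone. That epimer is ketone 18, where the route is rejoined.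

Step 8 (Negishi coupling). A cyclopropylzinc flanked by a quaternary carbon must be joined to a fully substituted alkene carbon, so transmetalation or reductive elimination may stall and give way to protodemetalation of the zinc reagent and reductive deiodination of the enone. The fallback joins two sp2 carbons first and makes the cyclopropane afterwards. It sets out from iodide 7 and iodoenone 4. Palladium-catalysed stannylation of 7 (Bu3SnSnBu3, PdCl2(PPh3)2, THF) gives the Z-vinylstannane F7. Stille coupling with 4 (Pd2(dba)3, AsPh3, CuI, NMP, rt) gives the Z-dienone alcohol F8. The cyclopropanation conditions of step 5 then give the cis-cyclopropylmethanol F9. Dess–Martin oxidation gives the cyclopropanecarbaldehyde F10, to be used cold and at once, and Wittig methylenation as in step 7 returns to precursor 13.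

Further compounds
F1 | step 9 | 3-allyl-4-(tert-butyldimethylsilyloxy)-3-methyl-1-(trimethylsilyloxy)cyclopent-1-ene, allyl trans to the silyloxy group | C=CC[C@@]1(C)[C@H](O[Si](C)(C)C(C)(C)C)CC(O[Si](C)(C)C)=C1
F2 | step 9 | 3-methylbut-3-enal | C=C(C)CC=O
F3 | step 9 | 3-allyl-4-(tert-butyldimethylsilyloxy)-2-(1-hydroxy-3-methylbut-3-enyl)-3-methylcyclopentan-1-one (mixture at the two new centres) | C=CC[C@@]1(C)[C@H](O[Si](C)(C)C(C)(C)C)CC(=O)C1C(O)CC(C)=C
F4 | step 9 | bicyclic β-hydroxy ketone (C7 ketone, C8–H, C9–OH, C1(Me)=C2; mixture at C8 and C9) | CC1=CC[C@@]2(C)[C@H](O[Si](C)(C)C(C)(C)C)CC(=O)C2C(O)C1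
F5 | step 12 | C8 epimer of diol 17 (H8 on the upper face, cis ring fusion) | CC1=CC[C@@]2(C)[C@H](O[Si](C)(C)C(C)(C)C)C[C@@](O)(C(C)C)[C@H]2[C@H](O)C1
F6 | step 12 | C8 epimer of ketone 18 (cis ring fusion) | CC1=CC[C@@]2(C)[C@H](O[Si](C)(C)C(C)(C)C)C[C@@](O)(C(C)C)[C@H]2C(=O)C1
F7 | step 8 | (Z)-2-methyl-3-(tributylstannyl)prop-2-en-1-ol | CCCC[Sn](CCCC)(CCCC)/C=C(C)\CO
F8 | step 8 | (4R)-4-(tert-butyldimethylsilyloxy)-2-[(1Z)-3-hydroxy-2-methylprop-1-en-1-yl]-3-methylcyclopent-2-en-1-one | OC/C(C)=C\C1=C(C)[C@H](O[Si](C)(C)C(C)(C)C)CC1=O
F9 | step 8 | cis-cyclopropylmethanol (cyclopropane configuration of 13, CH2OH in place of vinyl) | OC[C@@]1(C)C[C@H]1C2=C(C)[C@H](O[Si](C)(C)C(C)(C)C)CC2=O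
F10 | step 8 | cis-cyclopropanecarbaldehyde (cyclopropane configuration of 13, CHO in place of vinyl) | O=C[C@@]1(C)C[C@H]1C2=C(C)[C@H](O[Si](C)(C)C(C)(C)C)CC2=O
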